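The earlier runs and the new flask stem from a simulated flask on assumed constants.

3 questions stand over amber and ochre, and I reckon them with one share and one clock.

| flask | substrate | first nucleophile | second nucleophile | protic impurity | temperature | remark | time |
|---|---|---|---|---|---|---|---|
| maple | 0.013 M | 0.060 M | 0.016 M | 6 mM | −5 °C | run made earlier |  |
| elm | 0.030 M | 0.060 M | 0.016 M | 6 mM | 10 °C | run made earlier |  |
| amber | 0.020 M | 0.0600 M | 0.0160 M | 6.00 mM | 0 °C |  | 12 h |
| ochre | 0.020 M | 0.0600 M | 0.0160 M | 6.00 mM | 20 °C |  | 12 h |

| maple: time / h | maple: target / % | elm: time / h | elm: target / % |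
|---|---|---|---|
| 1.00 | 4.3 | 0.667 | 20.8 |
| 3.00 | 11.9 | 2.00 | 45.1 |
| 5.00 | 18.6 | 3.00 | 55.4 |
| 8.00 | 26.6 | 5.00 | 65.4 |
| 12.0 | 36.2 | 8.00 | 69.4 |
| 15.0 | 42.0 | 10.0 | 70.1 |

(readings scatter by 0.3 percentage points)
1. the flask with the highest amount of target, in percent of the substrate charged ("all alike" if they lie within 1.5 percentage points) (amber / ochre / all alike)
2. final target, as a percentage of the substrate charged, in amber
3. final target, as a percentage of the substrate charged, in ochre
- the numbers in the tables scatter by 0.3 percentage points (one standard deviation)
- what may be going on: second nucleophile + intermediate -> other capture product; first nucleophile + protic impurity -> quenched reagent; substrate -> intermediate; first nucleophile + intermediate -> target; intermediate -> solvolysis product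

The substrate may open to the intermediate, which then ends as target, as other capture product or as solvolysis product. I take the opening as the rate-limiting step and the intermediate as used up as fast as it forms, so in my reckoning target follows spent substrate. Elm's readings flatten towards 70.1%, its last reading, and I call this s, the capture share: the part of the spent substrate that ends as target. I let the spent part grow first-order with a rate constant k. With s, elm's reading at 2.00 h gives k = 0.516 h⁻¹ at 10 °C, and maple's last reading gives k = 0.0609 h⁻¹ at −5 °C. As a check, these give 36.3% for maple at 12.0 h, a reading I did not use, and maple shows 36.2%. Amber and ochre charge first nucleophile like elm, and second nucleophile like elm, so I carry s over to both, though they hold less substrate than elm and differ from it in temperature.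

I assume k grows by a constant factor per degree. Amber lies a third of the way from maple to elm, so its k is 0.124 h⁻¹. Amber's curve starts along a line that would meet the level s at 8.05 h. Its knee stands there, at 44.3%, and at 12 h I reckon amber to have spent 77.4% and to reach 54.3%. Ochre's k comes to 2.14 h⁻¹, so its knee lies at 0.467 h and I reckon ochre to end on the level, at 70.1%. I therefore reckon ochre above amber by 16 percentage points.

The forecast names ochre, with 54% (50% to 58%) for amber and 69.5% (66% to 73%) for ochre: “Amber therefore reaches only about 79% conversion in 12 h, while ochre finishes.”

The flasks give 55.4% in amber and 69.6% in ochre, so ochre holds the most target.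

    second nucleophile + intermediate → other capture product (k = 22.0 M⁻¹ min⁻¹, Ea = 50.0 kJ mol⁻¹)
    first nucleophile + protic impurity → quenched reagent (k = 0.580 M⁻¹ min⁻¹, Ea = 67.0 kJ mol⁻¹)
    substrate → intermediate (k = 0.00210 min⁻¹, Ea = 90.0 kJ mol⁻¹)
    first nucleophile + intermediate → target (k = 18.0 M⁻¹ min⁻¹, Ea = 57.0 kJ mol⁻¹)
    intermediate → solvolysis product (k = 0.0490 min⁻¹, Ea = 88.0 kJ mol⁻¹)
    (constants at 0 °C)

Amber has spent 78.0% of its substrate by 12 h, and s on that part gives 54.7%. A repeat of amber at 15 °C has 0% substrate left at 12.0 h, so s puts its target at 70.1%, and that flask holds 70.3%.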